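The 20-membered ring is numbered from the lactone carbonyl (C1) to the carbinol carbon C19; C20–C24 form the side chain. The route rests on the C10–C11 bond: the homoallylic C11–O unit with its (8Z)-alkene is the retron of a 3,6-dihydro-2H-pyran. A catalytic asymmetric hetero-Diels–Alder reaction of ethyl glyoxylate with 1-methoxybutadiene closes this temporary ring by forming C10–C11 (and O–C7), sets C11 and locks the C8=C9 Z geometry; C11 then controls C12 by chelation. Later the ring is opened at the acetal carbon C7, its oxygen leaves as a mesylate when the C11–C12 epoxide closes, and a Nozaki–Hiyama–Kishi reaction at C5–C6 closes the macrocycle.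

Key step: step 1

Assumption: where a chiral catalyst or reagent is named, it is the enantiomer expected from its established sense of induction with simple substrates; the configurations drawn are those the route requires.

Step 1
Reactants: 1 ethyl glyoxylate (freshly distilled); 2 (E)-1-methoxybuta-1,3-diene
Product: 3 ethyl (2S,6R)-6-methoxy-3,6-dihydro-2H-pyran-2-carboxylate
Conditions: (S)-BINOL/TiCl2(OiPr)2 (10 mol%), 4 Å MS, CH2Cl2, −30 °C
Reagents that add atoms: none
Why: The chiral titanium Lewis acid activates the glyoxylate aldehyde and the electron-rich diene adds in an asynchronous, endo-selective [4+2] hetero-Diels–Alder reaction, the known cycloaddition of glyoxylates with 1-alkoxydienes under BINOL–titanium catalysis. The six-membered dihydropyran closes by cycloaddition, forming C10–C11 (diene terminus to aldehyde carbon) and O–C7 (aldehyde oxygen to the future acetal carbon) in one operation. C11 is set by the catalyst, which directs the diene to the Si face of the bound glyoxylate; the acetal centre C7 (cis, endo) is inconsequential because it is destroyed in step 14. The ring holds C8=C9 cis, so the (8Z) geometry is fixed by construction, and the ring oxygen serves later as chelating handle (step 12) and as leaving group at C11 (step 16). The step needs regioselectivity (secured by the 1-methoxy donor), cycloaddition in preference to ene or open-chain aldol pathways (secured by the concerted endo pathway at low temperature) and enantiofacial control (catalyst).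

Step 2
Reactants: 3 ethyl (2S,6R)-6-methoxy-3,6-dihydro-2H-pyran-2-carboxylate
Product: 4 (2S,6R)-N,6-dimethoxy-N-methyl-3,6-dihydro-2H-pyran-2-carboxamide
Conditions: MeNHOMe·HCl, iPrMgCl, THF, −20 °C
Reagents that add atoms: N,O-dimethylhydroxylamine hydrochloride, CNOC.Cl
Why: Weinreb amide formation by aminolysis of the ester with the chloromagnesium amide runs at low temperature and should not epimerise the α-alkoxy centre C11.

Step 3
Reactants: 5 3-(trimethylsilyl)prop-2-ynal; 6 tert-butyl[(1-methoxyethenyl)oxy]dimethylsilane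
Product: 7 methyl (3S)-3-hydroxy-5-(trimethylsilyl)pent-4-ynoate
Conditions: SiCl4, chiral binaphthyldiamine-derived bisphosphoramide (5 mol%, enantiomer directing Si-face attack), CH2Cl2, −78 °C; aq. NaHCO3/KF
Reagents that add atoms: none
Why: In this enantioselective Mukaiyama aldol addition the phosphoramide-bound silicon cation activates the conjugated ynal and controls its face, which sets the future C15.

Step 4
Reactants: 7 methyl (3S)-3-hydroxy-5-(trimethylsilyl)pent-4-ynoate
Product: 8 methyl (3S)-3-methoxy-5-(trimethylsilyl)pent-4-ynoate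
Conditions: Me3OBF4, 1,8-bis(dimethylamino)naphthalene, CH2Cl2, 0 °C to rt
Reagents that add atoms: trimethyloxonium tetrafluoroborate, C[O+](C)C.F[B-](F)(F)F
Why: O-Methylation with Meerwein's salt under non-nucleophilic buffering avoids the retro-aldol and β-elimination pathways of a basic Williamson methylation.

Step 5
Reactants: 8 methyl (3S)-3-methoxy-5-(trimethylsilyl)pent-4-ynoate
Product: 10 (5S)-5-methoxy-7-(trimethylsilyl)hept-6-yn-3-one, via Weinreb amide 9 (not isolated)
Conditions: MeNHOMe·HCl, EtMgBr (excess), THF, −20 to 0 °C; aq. NH4Cl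
Reagents that add atoms: ethylmagnesium bromide, CC[Mg]Br
Why: In this one-pot Weinreb ketone synthesis the bromomagnesium amide converts the ester into the Weinreb amide and EtMgBr then adds once to a stable chelate, so the ethyl ketone appears only on work-up.

Step 6
Reactants: 10 (5S)-5-methoxy-7-(trimethylsilyl)hept-6-yn-3-one; 11 (2E,4E)-hexa-2,4-dienal
Product: 12 (3S,6S,7R,8E,10E)-7-hydroxy-3-methoxy-6-methyl-1-(trimethylsilyl)dodeca-8,10-dien-1-yn-5-one
Conditions: (−)-Ipc2BOTf, iPr2NEt, CH2Cl2, −78 °C; then 11, −78 to −20 °C; H2O2, pH 7 buffer, MeOH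
Reagents that add atoms: none
Why: In this boron-mediated aldol reaction the Z-enol borinate formed on the ethyl side reacts through a chair transition state to give the 18,19-syn adduct, and the isopinocampheyl ligands direct attack to the Si face of the dienal, which sets C18 and C19.

Step 7
Reactants: 12 (3S,6S,7R,8E,10E)-7-hydroxy-3-methoxy-6-methyl-1-(trimethylsilyl)dodeca-8,10-dien-1-yn-5-one
Product: 13 C13–C24 unit as 17,19-anti diol 19-benzoate with free 17-hydroxyl
Conditions: PhCHO, SmI2 (30 mol%), THF, −10 °C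
Reagents that add atoms: benzaldehyde, O=Cc1ccccc1
Why: In the Evans–Tishchenko reduction the samarium-bound hemiacetal of benzaldehyde delivers hydride intramolecularly to the C17 ketone, which sets C17 anti to C19 and leaves C19 as benzoate and C17 as free alcohol.

Step 8
Reactants: 13 C13–C24 unit as 17,19-anti diol 19-benzoate with free 17-hydroxyl
Product: 14 17-O-triethylsilyl ether of 13
Conditions: TESOTf, 2,6-lutidine, CH2Cl2, −78 °C
Reagents that add atoms: triethylsilyl trifluoromethanesulfonate, CC[Si](CC)(CC)OS(=O)(=O)C(F)(F)F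
Why: Fast low-temperature silyl ether formation caps the C17 hydroxyl before the benzoate can migrate.

Step 9
Reactants: 14 17-O-triethylsilyl ether of 13
Product: 15 (22R,23R)-22,23-epoxide of 14
Conditions: D-fructose-derived Shi ketone (30 mol%), KHSO5 (Oxone), K2CO3, Bu4NHSO4, MeCN/dimethoxymethane/aq. borate buffer (pH 10.5), 0 °C
Reagents that add atoms: potassium peroxymonosulfate, [K+].[O-]S(=O)(=O)OO
Why: In the Shi epoxidation the chiral dioxirane attacks the distal, more electron-rich E-alkene (the proximal one is deactivated by the allylic benzoate) through the spiro transition state, which sets C22 and C23 under catalyst control.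

Step 10
Reactants: 15 (22R,23R)-22,23-epoxide of 14
Product: 16 terminal alkyne of the C13–C24 fragment
Conditions: K2CO3 (cat.), MeOH, 0 °C
Reagents that add atoms: none
Why: Protodesilylation of the C-silyl alkyne by methanolysis is much faster than cleavage of the hindered secondary benzoate.

Step 11
Reactants: 16 terminal alkyne of the C13–C24 fragment; 4 (2S,6R)-N,6-dimethoxy-N-methyl-3,6-dihydro-2H-pyran-2-carboxamide
Product: 17 C12 ynone joining the dihydropyran to the C13–C24 fragment
Conditions: LiHMDS, THF, −78 °C; then 4, −78 to −30 °C; aq. NH4Cl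
Reagents that add atoms: none
Why: In this Weinreb ketone synthesis the lithium acetylide adds once to the amide and the chelate collapses to the ynone only on work-up, which joins the halves at C12–C13 without touching benzoate or epoxide.

Step 12
Reactants: 17 C12 ynone joining the dihydropyran to the C13–C24 fragment
Product: 18 tertiary propargylic alcohol at C12
Conditions: MeMgBr, CH2Cl2/Et2O, −78 °C
Reagents that add atoms: methylmagnesium bromide, C[Mg]Br
Why: In this chelation-controlled Grignard addition (Cram chelate model) magnesium bridges the ketone oxygen and the ring oxygen on C11 and methyl adds 1,2 from the face of the C11 hydrogen, which sets C12 as required for the (11R,12R)-epoxide.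

Step 13
Reactants: 18 tertiary propargylic alcohol at C12
Product: 19 (13Z)-allylic alcohol
Conditions: H2 (1 atm), Pd/CaCO3 poisoned with Pb(OAc)2 (Lindlar catalyst), quinoline, EtOAc, rt
Reagents that add atoms: none
Why: Lindlar semihydrogenation delivers hydrogen syn to give the (13Z)-alkene, and tertiary propargylic alcohols and vinyl epoxides should survive if uptake is stopped at one equivalent.

Step 14
Reactants: 19 (13Z)-allylic alcohol
Product: 20 lactol at C7 (anomers)
Conditions: PPTS (cat.), acetone/H2O (10:1), 0 °C to rt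
Reagents that add atoms: water, O
Why: Acetal hydrolysis of the allylic acetal proceeds under very mild acid through a conjugated oxocarbenium ion, and the Z-hydroxy-enal stays closed as the lactol, which protects the C8=C9 geometry.

Step 15
Reactants: 20 lactol at C7 (anomers)
Product: 21 open-chain (6Z,8Z)-6-iodo-6,8-diene 11,12-diol
Conditions: EtPPh3I, n-BuLi, THF; I2, −78 °C; NaHMDS, −20 °C; then 20 (ylide in excess), −78 to −20 °C
Reagents that add atoms: ethyltriphenylphosphonium iodide, CC[P+](c1ccccc1)(c1ccccc1)c1ccccc1.[I-]; iodine, II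
Why: In this Stork–Zhao olefination the α-iodo ylide Ph3P=C(I)CH3 intercepts the open hydroxy-enal form of the lactol, and kinetic oxaphosphetane formation places iodine cis to C8 to give the (6Z)-iodide while the 8Z alkene is kept.

Step 16
Reactants: 21 open-chain (6Z,8Z)-6-iodo-6,8-diene 11,12-diol
Product: 24 (11R,12R)-epoxide with free 19-hydroxyl, via mesylate 22 (not isolated), via epoxy benzoate 23 (not isolated)
Conditions: MsCl, Et3N, CH2Cl2, −10 °C; then K2CO3, MeOH, rt
Reagents that add atoms: none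
Why: Mesylation takes the secondary C11 hydroxyl beside the tertiary C12 hydroxyl, an intramolecular Williamson reaction by the C12 alkoxide inverts C11 to close the epoxide, and continued methanolysis removes the benzoate.

Step 17
Reactants: 25 ethyl 2-[bis(2,2,2-trifluoroethoxy)phosphoryl]propanoate
Product: 26 2-[bis(2,2,2-trifluoroethoxy)phosphoryl]propanoic acid
Conditions: Me3SnOH, 1,2-dichloroethane, 80 °C; 1 M HCl
Reagents that add atoms: trimethyltin hydroxide, C[Sn](C)(C)O
Why: Ester hydrolysis with Me3SnOH is neutral and should spare the base-labile trifluoroethyl phosphonate esters.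

Step 18
Reactants: 24 (11R,12R)-epoxide with free 19-hydroxyl; 26 2-[bis(2,2,2-trifluoroethoxy)phosphoryl]propanoic acid
Product: 27 19-O-phosphonopropanoyl ester of 24
Conditions: DCC, DMAP (cat.), CH2Cl2, 0 °C to rt
Reagents that add atoms: none
Why: Steglich esterification acylates the only free hydroxyl (C19), and using the phosphonate acid instead of a (Z)-enoic acid removes any risk of Z to E isomerisation during ester formation.

Step 19
Reactants: 28 methyl (R)-3-hydroxy-2-methylpropanoate
Product: 29 methyl (R)-2-methyl-3-[(triethylsilyl)oxy]propanoate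
Conditions: TESCl, imidazole, CH2Cl2, 0 °C
Reagents that add atoms: chlorotriethylsilane, CC[Si](Cl)(CC)CC
Why: Silylation of the primary alcohol installs a group that can later be oxidised directly to the aldehyde; the stereocentre (future C4) comes from the chiral pool.

Step 20
Reactants: 29 methyl (R)-2-methyl-3-[(triethylsilyl)oxy]propanoate
Product: 30 (R)-2-methyl-3-[(triethylsilyl)oxy]propanal
Conditions: DIBAL-H, CH2Cl2, −78 °C; Rochelle salt
Reagents that add atoms: none
Why: In this partial ester reduction the aluminium hemiacetal is stable at −78 °C, so reduction stops at the aldehyde without epimerising the α-centre.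

Step 21
Reactants: 27 19-O-phosphonopropanoyl ester of 24; 30 (R)-2-methyl-3-[(triethylsilyl)oxy]propanal
Product: 31 seco (2Z)-enoate with 5-O-triethylsilyl ether
Conditions: KHMDS, 18-crown-6, THF, −78 °C; then 30
Reagents that add atoms: none
Why: The Still–Gennari olefination, with an electron-poor trifluoroethyl phosphonate and a dissociated potassium ion, makes the addition step irreversible and should give the (2Z)-trisubstituted enoate.

Step 22
Reactants: 31 seco (2Z)-enoate with 5-O-triethylsilyl ether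
Product: 32 seco C5 aldehyde
Conditions: (COCl)2, DMSO, CH2Cl2, −78 to −40 °C; iPr2NEt, −78 °C; cold pH 7 buffer
Reagents that add atoms: none
Why: Swern oxidation converts the primary triethylsilyl ether directly into the aldehyde while the secondary silyl ether is untouched, so the free (Z)-δ-hydroxy enoate, which would lactonise, is never formed.

Step 23
Reactants: 32 seco C5 aldehyde
Product: 33 macrocyclic C5 alcohol (both epimers)
Conditions: CrCl2 (excess), NiCl2 (1 mol%), DMSO, rt, high dilution (1 mM)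
Reagents that add atoms: none
Why: In this Nozaki–Hiyama–Kishi macrocyclisation zerovalent nickel inserts into the C6–I bond with retention of geometry, the vinylchromium species adds to the C5 aldehyde under neutral conditions, and the C5 epimers converge in step 24.

Step 24
Reactants: 33 macrocyclic C5 alcohol (both epimers)
Product: 34 17-O-triethylsilyl ether of the target
Conditions: Dess–Martin periodinane, NaHCO3, CH2Cl2, 0 °C
Reagents that add atoms: none
Why: Buffered Dess–Martin oxidation, applied at once to the crude carbinol, converts both epimers into the (6Z,8Z)-dienone without base, so C4 should not epimerise.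

Step 25
Reactants: 34 17-O-triethylsilyl ether of the target
Product: 35 target macrolide
Conditions: HF·pyridine, pyridine, THF, 0 °C
Reagents that add atoms: none
Why: Buffered fluoride desilylation of the secondary triethylsilyl ether is mild enough to leave both vinyl epoxides and the base-sensitive C4 centre intact.

Compound list (locants are those of the target; unless stated, stereocentres have the spatial arrangement they have in the target)

1 | ethyl glyoxylate | CCOC(=O)C=O | starting material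
2 | (E)-1-methoxybuta-1,3-diene | CO/C=C/C=C | starting material
3 | ethyl (2S,6R)-6-methoxy-3,6-dihydro-2H-pyran-2-carboxylate (cis; pyran C2 = C11, C6 = C7) | CCOC(=O)[C@@H]1CC=C[C@H](OC)O1 | intermediate
4 | (2S,6R)-N,6-dimethoxy-N-methyl-3,6-dihydro-2H-pyran-2-carboxamide | CON(C)C(=O)[C@@H]1CC=C[C@H](OC)O1 | intermediate
5 | 3-(trimethylsilyl)prop-2-ynal | C[Si](C)(C)C#CC=O | starting material
6 | tert-butyl[(1-methoxyethenyl)oxy]dimethylsilane | COC(=C)O[Si](C)(C)C(C)(C)C | starting material
7 | methyl (3S)-3-hydroxy-5-(trimethylsilyl)pent-4-ynoate | COC(=O)C[C@H](O)C#C[Si](C)(C)C | intermediate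
8 | methyl (3S)-3-methoxy-5-(trimethylsilyl)pent-4-ynoate | COC(=O)C[C@H](OC)C#C[Si](C)(C)C | intermediate
9 | (3S)-N,3-dimethoxy-N-methyl-5-(trimethylsilyl)pent-4-ynamide | CON(C)C(=O)C[C@H](OC)C#C[Si](C)(C)C | intermediate
10 | (5S)-5-methoxy-7-(trimethylsilyl)hept-6-yn-3-one | CCC(=O)C[C@H](OC)C#C[Si](C)(C)C | intermediate
11 | (2E,4E)-hexa-2,4-dienal | C/C=C/C=C/C=O | starting material
12 | (3S,6S,7R,8E,10E)-7-hydroxy-3-methoxy-6-methyl-1-(trimethylsilyl)dodeca-8,10-dien-1-yn-5-one (C13–C24 unit, 18,19-syn) | C[Si](C)(C)C#C[C@@H](OC)CC(=O)[C@@H](C)[C@H](O)/C=C/C=C/C | intermediate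
13 | C13–C24 unit as 17,19-anti diol 19-benzoate with free 17-hydroxyl | C[Si](C)(C)C#C[C@@H](OC)C[C@@H](O)[C@@H](C)[C@H](OC(=O)c1ccccc1)/C=C/C=C/C | intermediate
14 | 17-O-triethylsilyl ether of 13 | C[Si](C)(C)C#C[C@@H](OC)C[C@@H](O[Si](CC)(CC)CC)[C@@H](C)[C@H](OC(=O)c1ccccc1)/C=C/C=C/C | intermediate
15 | (22R,23R)-22,23-epoxide of 14 | C[Si](C)(C)C#C[C@@H](OC)C[C@@H](O[Si](CC)(CC)CC)[C@@H](C)[C@H](OC(=O)c1ccccc1)/C=C/[C@H]1O[C@@H]1C | intermediate
16 | terminal alkyne of the C13–C24 fragment (15-OMe, 17-OTES, 19-OBz, 20E-alkene, trans-epoxide) | C#C[C@@H](OC)C[C@@H](O[Si](CC)(CC)CC)[C@@H](C)[C@H](OC(=O)c1ccccc1)/C=C/[C@H]1O[C@@H]1C | intermediate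
17 | C12 ynone joining the dihydropyran (C7 methyl acetal, C11 ring carbon) to the C13–C24 fragment | CO[C@H]1C=CC[C@H](O1)C(=O)C#C[C@@H](OC)C[C@@H](O[Si](CC)(CC)CC)[C@@H](C)[C@H](OC(=O)c1ccccc1)/C=C/[C@H]1O[C@@H]1C | intermediate
18 | tertiary propargylic alcohol at C12 | CO[C@H]1C=CC[C@H](O1)[C@](C)(O)C#C[C@@H](OC)C[C@@H](O[Si](CC)(CC)CC)[C@@H](C)[C@H](OC(=O)c1ccccc1)/C=C/[C@H]1O[C@@H]1C | intermediate
19 | (13Z)-allylic alcohol | CO[C@H]1C=CC[C@H](O1)[C@](C)(O)/C=C\[C@@H](OC)C[C@@H](O[Si](CC)(CC)CC)[C@@H](C)[C@H](OC(=O)c1ccccc1)/C=C/[C@H]1O[C@@H]1C | intermediate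
20 | lactol at C7 (anomers) | OC1C=CC[C@H](O1)[C@](C)(O)/C=C\[C@@H](OC)C[C@@H](O[Si](CC)(CC)CC)[C@@H](C)[C@H](OC(=O)c1ccccc1)/C=C/[C@H]1O[C@@H]1C | intermediate
21 | open-chain (6Z,8Z)-6-iodo-6,8-diene 11,12-diol (C11 opposite to the target epoxide carbon, C12 tertiary) | C/C(I)=C/C=C\C[C@H](O)[C@](C)(O)/C=C\[C@@H](OC)C[C@@H](O[Si](CC)(CC)CC)[C@@H](C)[C@H](OC(=O)c1ccccc1)/C=C/[C@H]1O[C@@H]1C | intermediate
22 | 11-O-mesylate of 21 | C/C(I)=C/C=C\C[C@H](OS(C)(=O)=O)[C@](C)(O)/C=C\[C@@H](OC)C[C@@H](O[Si](CC)(CC)CC)[C@@H](C)[C@H](OC(=O)c1ccccc1)/C=C/[C@H]1O[C@@H]1C | intermediate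
23 | (11R,12R)-epoxide with 19-benzoate | C/C(I)=C/C=C\C[C@H]1O[C@]1(C)/C=C\[C@@H](OC)C[C@@H](O[Si](CC)(CC)CC)[C@@H](C)[C@H](OC(=O)c1ccccc1)/C=C/[C@H]1O[C@@H]1C | intermediate
24 | (11R,12R)-epoxide with free 19-hydroxyl | C/C(I)=C/C=C\C[C@H]1O[C@]1(C)/C=C\[C@@H](OC)C[C@@H](O[Si](CC)(CC)CC)[C@@H](C)[C@H](O)/C=C/[C@H]1O[C@@H]1C | intermediate
25 | ethyl 2-[bis(2,2,2-trifluoroethoxy)phosphoryl]propanoate | CCOC(=O)C(C)P(=O)(OCC(F)(F)F)OCC(F)(F)F | starting material
26 | 2-[bis(2,2,2-trifluoroethoxy)phosphoryl]propanoic acid | CC(C(=O)O)P(=O)(OCC(F)(F)F)OCC(F)(F)F | intermediate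
27 | 19-O-{2-[bis(2,2,2-trifluoroethoxy)phosphoryl]propanoyl} ester of 24 (epimers at the phosphonate carbon) | C/C(I)=C/C=C\C[C@H]1O[C@]1(C)/C=C\[C@@H](OC)C[C@@H](O[Si](CC)(CC)CC)[C@@H](C)[C@H](OC(=O)C(C)P(=O)(OCC(F)(F)F)OCC(F)(F)F)/C=C/[C@H]1O[C@@H]1C | intermediate
28 | methyl (R)-3-hydroxy-2-methylpropanoate | OC[C@@H](C)C(=O)OC | starting material
29 | methyl (R)-2-methyl-3-[(triethylsilyl)oxy]propanoate | CC[Si](CC)(CC)OC[C@@H](C)C(=O)OC | intermediate
30 | (R)-2-methyl-3-[(triethylsilyl)oxy]propanal | CC[Si](CC)(CC)OC[C@@H](C)C=O | intermediate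
31 | seco (2Z)-enoate: 19-O-[(2Z,4S)-2,4-dimethyl-5-(triethylsilyloxy)pent-2-enoyl] derivative of 24 | C/C(I)=C/C=C\C[C@H]1O[C@]1(C)/C=C\[C@@H](OC)C[C@@H](O[Si](CC)(CC)CC)[C@@H](C)[C@H](OC(=O)/C(C)=C\[C@H](C)CO[Si](CC)(CC)CC)/C=C/[C@H]1O[C@@H]1C | intermediate
32 | seco C5 aldehyde: 19-O-[(2Z,4S)-2,4-dimethyl-5-oxopent-2-enoyl] derivative of 24 | C/C(I)=C/C=C\C[C@H]1O[C@]1(C)/C=C\[C@@H](OC)C[C@@H](O[Si](CC)(CC)CC)[C@@H](C)[C@H](OC(=O)/C(C)=C\[C@H](C)C=O)/C=C/[C@H]1O[C@@H]1C | intermediate
33 | macrocyclic C5 alcohol (both C5 epimers), 17-OTES | C/C1=C/C=C\C[C@H]2O[C@]2(C)/C=C\[C@@H](OC)C[C@@H](O[Si](CC)(CC)CC)[C@@H](C)[C@H](OC(=O)/C(C)=C\[C@H](C)C1O)/C=C/[C@H]1O[C@@H]1C | intermediate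
34 | 17-O-triethylsilyl ether of the target | C/C1=C/C=C\C[C@H]2O[C@]2(C)/C=C\[C@@H](OC)C[C@@H](O[Si](CC)(CC)CC)[C@@H](C)[C@H](OC(=O)/C(C)=C\[C@H](C)C1=O)/C=C/[C@H]1O[C@@H]1C | intermediate
35 | target macrolide (2Z,4S,6Z,8Z,11R,12R,13Z,15S,17R,18R,19R,20E,22R,23R) | CO[C@@H]1/C=C\[C@@]2(C)O[C@@H]2C/C=C\C=C(\C)C(=O)[C@@H](C)/C=C(/C)C(=O)O[C@H](/C=C/[C@H]2O[C@@H]2C)[C@H](C)[C@H](O)C1 | target

Total step count: 25. Longest linear sequence: 20 steps (steps 3–10, 11–16, 18 and 21–25, from 5 and 6 to 35).

Steps most likely to fail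

1. Step 15 (olefination of the lactol). The lactol may stay closed at the low temperature that the thermally fragile α-iodo ylide demands, so the olefination is slow and the ylide decays, or the hydroxy-enal isomerises to the E form under the basic conditions. The fallback sets out from 20 and comes back at 24, and it carries out the olefination on a free aldehyde. Luche reduction (NaBH4, CeCl3, MeOH) of 20 gives the (Z)-allylic triol F1. TESCl/imidazole at −40 °C silylates the primary allylic hydroxyl to give the bis-silyl ether F2. MsCl/Et3N gives the C11 mesylate F3, and NaH in THF closes the epoxide F4 with the benzoate intact. Direct Swern oxidation of the primary allylic silyl ether gives the (Z)-enal F5, which undergoes the Stork–Zhao olefination at −78 °C to give 23. K2CO3/MeOH then removes the benzoate to give 24.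

2. Step 23 (macrocyclisation). The β,γ-unsaturated aldehyde may epimerise at C4 or shift its C2=C3 bond before the slow ring closure, chromium halides may open a vinyl epoxide, or oligomers may form. The fallback sets out from 27 and comes back at 35; it forms C5–C6 first, intermolecularly, with a robust aldehyde and closes the ring by olefination. Commercial methyl (S)-3-hydroxy-2-methylpropanoate is silylated and reduced as in steps 19 and 20 to give the ester F6 and the aldehyde F7. CrCl2/NiCl2 coupling of 27 with F7 gives the C5 carbinol F8 (epimers), and TESOTf/2,6-lutidine gives the silyl ether F9. Swern oxidation of the primary silyl ether gives the C3 aldehyde F10. An intramolecular Still–Gennari reaction (KHMDS, 18-crown-6, high dilution) gives the macrocycle F11. HF·pyridine removes both silyl ethers to give the diol F12, and MnO2 oxidises only the dienylic C5 alcohol to give 35.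

3. Step 14 (acetal hydrolysis). Acid-catalysed opening of the side-chain vinyl epoxide and loss of the C17 silyl ether may compete with hydrolysis of the acetal. The fallback sets out from 3 and comes back at 20; it exchanges the anomeric group at the start for one that is removed oxidatively. Transacetalisation of 3 with 4-methoxybenzyl alcohol (PPTS, 4 Å MS) gives the PMB acetal F13. The chemistry of steps 2, 11, 12 and 13 then gives the Weinreb amide F14, the ynone F15, the tertiary alcohol F16 and the (13Z)-alkene F17. DDQ in CH2Cl2/pH 7 buffer cleaves the PMB acetal to the lactol 20 without acid.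

Further compounds
F1 | step 15 | (Z)-allylic triol from reduction of lactol 20 | OC/C=C\C[C@H](O)[C@](C)(O)/C=C\[C@@H](OC)C[C@@H](O[Si](CC)(CC)CC)[C@@H](C)[C@H](OC(=O)c1ccccc1)/C=C/[C@H]1O[C@@H]1C
F2 | step 15 | 7-O-triethylsilyl ether of F1 | CC[Si](CC)(CC)OC/C=C\C[C@H](O)[C@](C)(O)/C=C\[C@@H](OC)C[C@@H](O[Si](CC)(CC)CC)[C@@H](C)[C@H](OC(=O)c1ccccc1)/C=C/[C@H]1O[C@@H]1C
F3 | step 15 | 11-O-mesylate of F2 | CC[Si](CC)(CC)OC/C=C\C[C@H](OS(C)(=O)=O)[C@](C)(O)/C=C\[C@@H](OC)C[C@@H](O[Si](CC)(CC)CC)[C@@H](C)[C@H](OC(=O)c1ccccc1)/C=C/[C@H]1O[C@@H]1C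
F4 | step 15 | (11R,12R)-epoxide with 7-O-triethylsilyl ether and 19-benzoate | CC[Si](CC)(CC)OC/C=C\C[C@H]1O[C@]1(C)/C=C\[C@@H](OC)C[C@@H](O[Si](CC)(CC)CC)[C@@H](C)[C@H](OC(=O)c1ccccc1)/C=C/[C@H]1O[C@@H]1C
F5 | step 15 | (8Z)-C7 enal of the epoxide | O=C/C=C\C[C@H]1O[C@]1(C)/C=C\[C@@H](OC)C[C@@H](O[Si](CC)(CC)CC)[C@@H](C)[C@H](OC(=O)c1ccccc1)/C=C/[C@H]1O[C@@H]1C
F6 | step 23 | methyl (S)-2-methyl-3-[(triethylsilyl)oxy]propanoate | CC[Si](CC)(CC)OC[C@H](C)C(=O)OC
F7 | step 23 | (S)-2-methyl-3-[(triethylsilyl)oxy]propanal | CC[Si](CC)(CC)OC[C@H](C)C=O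
F8 | step 23 | C5 carbinol (epimers) from coupling of 27 with F7 | CC[Si](CC)(CC)OC[C@H](C)C(O)/C(C)=C\C=C/C[C@H]1O[C@]1(C)/C=C\[C@@H](OC)C[C@@H](O[Si](CC)(CC)CC)[C@@H](C)[C@H](OC(=O)C(C)P(=O)(OCC(F)(F)F)OCC(F)(F)F)/C=C/[C@H]1O[C@@H]1C
F9 | step 23 | 5-O-triethylsilyl ether of F8 | CC[Si](CC)(CC)OC[C@H](C)C(O[Si](CC)(CC)CC)/C(C)=C\C=C/C[C@H]1O[C@]1(C)/C=C\[C@@H](OC)C[C@@H](O[Si](CC)(CC)CC)[C@@H](C)[C@H](OC(=O)C(C)P(=O)(OCC(F)(F)F)OCC(F)(F)F)/C=C/[C@H]1O[C@@H]1C
F10 | step 23 | C3 aldehyde from F9 | O=C[C@H](C)C(O[Si](CC)(CC)CC)/C(C)=C\C=C/C[C@H]1O[C@]1(C)/C=C\[C@@H](OC)C[C@@H](O[Si](CC)(CC)CC)[C@@H](C)[C@H](OC(=O)C(C)P(=O)(OCC(F)(F)F)OCC(F)(F)F)/C=C/[C@H]1O[C@@H]1C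
F11 | step 23 | macrocycle with 5-O- and 17-O-triethylsilyl ethers | C/C1=C/C=C\C[C@H]2O[C@]2(C)/C=C\[C@@H](OC)C[C@@H](O[Si](CC)(CC)CC)[C@@H](C)[C@H](OC(=O)/C(C)=C\[C@H](C)C1O[Si](CC)(CC)CC)/C=C/[C@H]1O[C@@H]1C
F12 | step 23 | macrocyclic 5,17-diol | C/C1=C/C=C\C[C@H]2O[C@]2(C)/C=C\[C@@H](OC)C[C@@H](O)[C@@H](C)[C@H](OC(=O)/C(C)=C\[C@H](C)C1O)/C=C/[C@H]1O[C@@H]1C
F13 | step 14 | ethyl (2S)-6-[(4-methoxybenzyl)oxy]-3,6-dihydro-2H-pyran-2-carboxylate (anomers) | CCOC(=O)[C@@H]1CC=CC(OCc2ccc(OC)cc2)O1
F14 | step 14 | Weinreb amide of F13 | CON(C)C(=O)[C@@H]1CC=CC(OCc2ccc(OC)cc2)O1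
F15 | step 14 | C12 ynone with PMB acetal at C7 | COc1ccc(COC2C=CC[C@H](O2)C(=O)C#C[C@@H](OC)C[C@@H](O[Si](CC)(CC)CC)[C@@H](C)[C@H](OC(=O)c3ccccc3)/C=C/[C@H]3O[C@@H]3C)cc1
F16 | step 14 | tertiary propargylic alcohol with PMB acetal at C7 | COc1ccc(COC2C=CC[C@H](O2)[C@](C)(O)C#C[C@@H](OC)C[C@@H](O[Si](CC)(CC)CC)[C@@H](C)[C@H](OC(=O)c3ccccc3)/C=C/[C@H]3O[C@@H]3C)cc1
F17 | step 14 | (13Z)-allylic alcohol with PMB acetal at C7 | COc1ccc(COC2C=CC[C@H](O2)[C@](C)(O)/C=C\[C@@H](OC)C[C@@H](O[Si](CC)(CC)CC)[C@@H](C)[C@H](OC(=O)c3ccccc3)/C=C/[C@H]3O[C@@H]3C)cc1
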